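A direct plan would metalate 3,5-dimethoxytoluene A1 and 1,2,4,5-tetramethoxy-3-methylbenzene A2 with n-BuLi and alkylate the two aryllithiums in turn with 1,14-dibromotetradecane A3, which would give hexamethyl ether A4 with both arenes on the chain.
BBr3 would then strip all six O-methyl groups to hexol A5, IBX would take this to bis-quinone A6, which lacks the ring A methoxy group, and a copper-mediated oxidative addition of methanol to the last ring C–H would have to finish the synthesis.
Its weakest steps would be: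
- the closing methoxylation of A6: addition of an alcohol to a hydroxyquinone C–H under divalent copper and O2 has no precedent, and it would be the last step, on a substrate and a product whose two rings both bind the metal;
- the exhaustive demethylation with the IBX oxygenation: six methyl ethers are carried only to be erased, the one O-methyl group that the target keeps is lost with them, and an air-sensitive hexol must be oxygenated on one ring only;
- the two aryllithium alkylations: SN2 attack of aryllithiums flanked by two methoxy groups on a long primary bromide competes with elimination and bromine–lithium exchange, and this disconnection ties the plan to preformed, fully O-methylated arenes.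

**Retrosynthetic overview**
Ring A and ring B are both hexasubstituted 1,4-benzoquinones in which C1(=O)–C2(OH)–C3(chain CH2)–C4(=O) is a squaric acid pattern (four contiguous carbons, three oxygenated) and C5(O)–C6(CH3) is a propenyl ether; the rings differ only at O5 (OCH3 in ring A, OH in ring B).
Each ring is therefore cut at C1–C6 and C4–C5. The chain is first joined to two squarate esters (bis-dione 11), the C1–C6 bonds are made by 1,2-addition of two 2-lithiopropenyl ethers (O-methyl for ring A, O-tert-butyl for ring B), and the C4–C5 bonds of both rings are closed together by thermal 4π ring opening and 6π ring closure; neither six-membered ring exists before that step.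
The ring A methoxy group arrives inside a building block and is never put on a ring C–H, no O-methyl group is made in order to be removed, all twelve ring substituents are placed by construction, and the only deprotection is the acidolysis of three tert-butyl groups.

Key step: step 7

Remark: the target has no stereocentre; the carbinol centres of 10, 13 and 15 are destroyed in step 7, so these compounds are carried as stereoisomer mixtures, and only the (Z) geometry of bromo enol ethers 2 and 6 matters (it keeps lithium cis to oxygen after exchange).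

Step 1
Reactants: 1 2-bromo-1,1-dimethoxypropane
Product: 2 (Z)-2-bromo-1-methoxyprop-1-ene
Conditions: TMSOTf (1.1 equiv), i-Pr2NEt (1.3 equiv), CH2Cl2, −20 °C to rt; fractional distillation, (Z)-isomer collected
Reagents that add atoms: none
Why: TMSOTf ionises the acetal to an oxocarbenium ion and the hindered amine removes the only β-hydrogen (at C2), an acetal-to-enol-ether elimination that keeps bromine on C2, and the (Z)-isomer (Br cis to OMe) is taken on because only it gives a chelated lithium reagent.

Step 2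
Reactants: 3 allyl tert-butyl ether
Product: 4 (Z)-1-tert-butoxyprop-1-ene
Conditions: KOt-Bu (0.3 equiv), DMSO, rt to 60 °C; distillation
Reagents that add atoms: none
Why: Base-mediated allyl-to-propenyl ether isomerisation runs through a potassium-chelated cisoid allyl anion and should therefore give the (Z)-enol ether.

Step 3
Reactants: 4 (Z)-1-tert-butoxyprop-1-ene
Product: 6 (Z)-2-bromo-1-tert-butoxyprop-1-ene, via dibromo ether 5 (not isolated)
Conditions: Br2 (1.0 equiv), pentane, −78 °C; then Et3N (2.5 equiv), −78 °C to 35 °C; distillation from K2CO3 under reduced pressure, (Z)-isomer collected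
Reagents that add atoms: bromine, BrBr
Why: Bromine adds across the electron-rich enol ether and the amine then removes HBr from the α-bromo ether (ionisation at C1, loss of H from C2), the classical bromination–dehydrobromination route to β-bromo enol ethers, carried out cold so that the tert-butyl oxocarbenium ion does not fragment.

Step 4
Reactants: 7 1,14-dibromotetradecane; 8 di-tert-butyl squarate (3,4-di-tert-butoxycyclobut-3-ene-1,2-dione; two molecules are taken up per molecule of 7)
Product: 11 4,4'-(tetradecane-1,14-diyl)bis(3-tert-butoxycyclobut-3-ene-1,2-dione), via tetradecanediyl di-Grignard reagent 9 (not isolated), via bis(bromomagnesium alkoxide) 10 (not isolated)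
Conditions: 7 added slowly to Mg (excess), THF, 50 °C; cannulated into 8 (2.3 equiv), THF, −78 °C; TFAA (2.5 equiv), −78 °C to 0 °C; aq. NaHCO3
Reagents that add atoms: di-tert-butyl squarate (the second molecule of 8, which supplies the four-membered ring at the other chain end), CC(C)(C)OC1=C(OC(C)(C)C)C(=O)C1=O
Why: Each of the two carbon–magnesium ends adds 1,2 to one carbonyl of its own molecule of the squaric diester (Grignard addition, two molecules of 8 per chain), and TFAA then acylates each alkoxide so that ionisation and loss of tert-butyl trifluoroacetate transpose the carbonyl, the standard entry to 3-alkoxy-4-alkylcyclobutenediones.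

Step 5
Reactants: 11 4,4'-(tetradecane-1,14-diyl)bis(3-tert-butoxycyclobut-3-ene-1,2-dione); 2 (Z)-2-bromo-1-methoxyprop-1-ene
Product: 13 3-tert-butoxy-4-{14-[2-tert-butoxy-3-hydroxy-3-[(Z)-1-methoxyprop-1-en-2-yl]-4-oxocyclobut-1-en-1-yl]tetradecyl}cyclobut-3-ene-1,2-dione, via methoxypropenyllithium 12 (not isolated)
Conditions: 2 (1.0 equiv), t-BuLi (1.95 equiv), Et2O, −78 °C; cannulated slowly into 11 (3.0 equiv), THF, −78 °C; AcOH (1.1 equiv), −78 °C; chromatography on Et3N-deactivated silica, unreacted 11 recovered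
Reagents that add atoms: none
Why: Bromine–lithium exchange with retention gives a vinyllithium held by O–Li chelation against β-elimination, which adds 1,2 to the more electrophilic carbonyl of one dione (the one next to C–Ot-Bu, the other being a vinylogous ester carbonyl), while the threefold excess of the symmetrical bis-dione keeps the second end free; the new carbinol centre is racemic and is destroyed in step 7.

Step 6
Reactants: 13 3-tert-butoxy-4-{14-[2-tert-butoxy-3-hydroxy-3-[(Z)-1-methoxyprop-1-en-2-yl]-4-oxocyclobut-1-en-1-yl]tetradecyl}cyclobut-3-ene-1,2-dione; 6 (Z)-2-bromo-1-tert-butoxyprop-1-ene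
Product: 15 3-tert-butoxy-2-{14-[2-tert-butoxy-3-[(Z)-1-tert-butoxyprop-1-en-2-yl]-3-hydroxy-4-oxocyclobut-1-en-1-yl]tetradecyl}-4-hydroxy-4-[(Z)-1-methoxyprop-1-en-2-yl]cyclobut-2-en-1-one, via tert-butoxypropenyllithium 14 (not isolated)
Conditions: 6 (2.4 equiv), t-BuLi (4.7 equiv), Et2O, −78 °C; 13 (1.0 equiv) in THF added, −78 °C; AcOH (2.2 equiv), −78 °C; rapid filtration through Et3N-deactivated silica
Reagents that add atoms: none
Why: The same regioselective 1,2-addition of the tert-butoxy analogue to the remaining dione places the second propenyl ether, the first equivalent of 14 being spent on the tertiary hydroxyl of 13; the second carbinol centre forms without control, which is irrelevant.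

Step 7
Reactants: 15 3-tert-butoxy-2-{14-[2-tert-butoxy-3-[(Z)-1-tert-butoxyprop-1-en-2-yl]-3-hydroxy-4-oxocyclobut-1-en-1-yl]tetradecyl}-4-hydroxy-4-[(Z)-1-methoxyprop-1-en-2-yl]cyclobut-2-en-1-one
Product: 18 2-tert-butoxy-3-[14-(2,5-di-tert-butoxy-4-methyl-3,6-dioxocyclohexa-1,4-dien-1-yl)tetradecyl]-5-methoxy-6-methylcyclohexa-2,5-diene-1,4-dione, via bis(dienylketene) 16 (not isolated), via bis-hydroquinone 17 (not isolated)
Conditions: degassed toluene (0.01 M), 110 °C, 3 h; cooled to rt, Ag2O (5 equiv), K2CO3, 1 h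
Reagents that add atoms: none
Why: Each 4-hydroxycyclobutenone opens by thermal conrotatory 4π cleavage of the bond between its ketone carbon (future C4) and its carbinol carbon (future C1), the hydroxyl turning outward so that the propenyl ether turns inward next to the ketene, and disrotatory 6π electrocyclization of the dienylketene forms the C4–C5 bond, after which enolization gives the hydroquinone and Ag2O dehydrogenates it. The closest known reaction type is the Moore rearrangement of 4-alkenyl-4-hydroxycyclobutenones to hydroquinones, here run at both ends of the chain in one flask. Both six-membered rings close in the 6π mode from open-chain trienes, so the precursor holds no ring larger than four atoms and no ring is closed against strain. No stereocentre is formed, and the two carbinol centres and both enol ether geometries are erased by aromatization. The selectivity needed is regiochemical only and is secured by the substrate: C2–O and C3–chain come from the squarate carbons, C5–O and C6–CH3 from the propenyl unit, and the outward rotation of OH is the known torquoselectivity of these ring openings. The alkoxy group sits on the inner face of the closing terminus, which should slow the closure, so high dilution is used to keep the ketenes from intermolecular capture.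

Step 8
Reactants: 18 2-tert-butoxy-3-[14-(2,5-di-tert-butoxy-4-methyl-3,6-dioxocyclohexa-1,4-dien-1-yl)tetradecyl]-5-methoxy-6-methylcyclohexa-2,5-diene-1,4-dione
Product: 19 2,5-dihydroxy-3-[14-(2-hydroxy-5-methoxy-4-methyl-3,6-dioxocyclohexa-1,4-dien-1-yl)tetradecyl]-6-methylcyclohexa-2,5-diene-1,4-dione (target)
Conditions: TFA/CH2Cl2 (1:4), 0 °C to rt, 1 h; evaporation, recrystallisation
Reagents that add atoms: none
Why: Anhydrous TFA cleaves the three vinylogous tert-butyl esters by the tert-butyl cation (E1) pathway and leaves the vinylogous methyl ester of ring A untouched, since that group can only be cleaved by addition–elimination of water.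

**Compound list**
1 | 2-bromo-1,1-dimethoxypropane (racemic) | COC(OC)C(C)Br | starting material
2 | (Z)-2-bromo-1-methoxyprop-1-ene | CO/C=C(/C)Br | intermediate
3 | allyl tert-butyl ether (3-tert-butoxyprop-1-ene) | C=CCOC(C)(C)C | starting material
4 | (Z)-1-tert-butoxyprop-1-ene | C/C=C\OC(C)(C)C | intermediate
5 | 1,2-dibromo-1-tert-butoxypropane (diastereomer mixture) | CC(Br)C(Br)OC(C)(C)C | intermediate
6 | (Z)-2-bromo-1-tert-butoxyprop-1-ene | CC(C)(C)O/C=C(/C)Br | intermediate
7 | 1,14-dibromotetradecane | BrCCCCCCCCCCCCCCBr | starting material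
8 | di-tert-butyl squarate (3,4-di-tert-butoxycyclobut-3-ene-1,2-dione) | CC(C)(C)OC1=C(OC(C)(C)C)C(=O)C1=O | starting material
9 | tetradecane-1,14-diylbis(magnesium bromide) | Br[Mg]CCCCCCCCCCCCCC[Mg]Br | intermediate
10 | bis(bromomagnesium alkoxide) of 4,4'-(tetradecane-1,14-diyl)bis(2,3-di-tert-butoxy-4-hydroxycyclobut-2-en-1-one) (stereoisomer mixture) | CC(C)(C)OC1=C(OC(C)(C)C)C(O[Mg]Br)(CCCCCCCCCCCCCCC2(O[Mg]Br)C(OC(C)(C)C)=C(OC(C)(C)C)C2=O)C1=O | intermediate
11 | 4,4'-(tetradecane-1,14-diyl)bis(3-tert-butoxycyclobut-3-ene-1,2-dione) | CC(C)(C)OC1=C(CCCCCCCCCCCCCCC2=C(OC(C)(C)C)C(=O)C2=O)C(=O)C1=O | intermediate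
12 | (E)-(1-methoxyprop-1-en-2-yl)lithium (Li cis to OMe) | CO/C=C(/C)[Li] | intermediate
13 | 3-tert-butoxy-4-{14-[2-tert-butoxy-3-hydroxy-3-[(Z)-1-methoxyprop-1-en-2-yl]-4-oxocyclobut-1-en-1-yl]tetradecyl}cyclobut-3-ene-1,2-dione (racemic) | CC(C)(C)OC1=C(CCCCCCCCCCCCCCC2=C(OC(C)(C)C)C(O)(/C(C)=C\OC)C2=O)C(=O)C1=O | intermediate
14 | (E)-(1-tert-butoxyprop-1-en-2-yl)lithium (Li cis to Ot-Bu) | CC(C)(C)O/C=C(/C)[Li] | intermediate
15 | 3-tert-butoxy-2-{14-[2-tert-butoxy-3-[(Z)-1-tert-butoxyprop-1-en-2-yl]-3-hydroxy-4-oxocyclobut-1-en-1-yl]tetradecyl}-4-hydroxy-4-[(Z)-1-methoxyprop-1-en-2-yl]cyclobut-2-en-1-one (diastereomer mixture) | CO\C=C(C)/C1(O)C(OC(C)(C)C)=C(CCCCCCCCCCCCCCC2=C(OC(C)(C)C)C(O)(/C(C)=C\OC(C)(C)C)C2=O)C1=O | intermediate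
16 | bis(dienylketene): tetradecane-1,14-diyl chain carrying at each end a 2-substituted 3-tert-butoxy-4-hydroxy-5-methyl-6-alkoxyhexa-1,3,5-trien-1-one (alkoxy = methoxy at one end and tert-butoxy at the other; propenyl unit cis to the ketene; enol ether Z) | CO\C=C(C)/C(O)=C(OC(C)(C)C)\C(CCCCCCCCCCCCCCC(=C=O)\C(OC(C)(C)C)=C(O)/C(C)=C\OC(C)(C)C)=C=O | intermediate
17 | 3-tert-butoxy-2-[14-(2,5-di-tert-butoxy-3,6-dihydroxy-4-methylphenyl)tetradecyl]-6-methoxy-5-methylbenzene-1,4-diol | COc1c(C)c(O)c(OC(C)(C)C)c(CCCCCCCCCCCCCCc2c(O)c(OC(C)(C)C)c(C)c(O)c2OC(C)(C)C)c1O | intermediate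
18 | 2-tert-butoxy-3-[14-(2,5-di-tert-butoxy-4-methyl-3,6-dioxocyclohexa-1,4-dien-1-yl)tetradecyl]-5-methoxy-6-methylcyclohexa-2,5-diene-1,4-dione | COC1=C(C)C(=O)C(OC(C)(C)C)=C(CCCCCCCCCCCCCCC2=C(OC(C)(C)C)C(=O)C(C)=C(OC(C)(C)C)C2=O)C1=O | intermediate
19 | 2,5-dihydroxy-3-[14-(2-hydroxy-5-methoxy-4-methyl-3,6-dioxocyclohexa-1,4-dien-1-yl)tetradecyl]-6-methylcyclohexa-2,5-diene-1,4-dione | COC1=C(C)C(=O)C(O)=C(CCCCCCCCCCCCCCC2=C(O)C(=O)C(C)=C(O)C2=O)C1=O | target

**Step count and risk**
Total: 8 steps (three short reagent steps, five on the main line). Longest linear sequence: 5 steps (steps 4 to 8).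

Steps most likely to fail:

1. Step 7 (twofold ring expansion). Closure onto a terminus that carries its alkoxy group on the inner face may be slow, so that a ketene at one chain end is captured by the phenolic hydroxyls of a ring already formed (in the same or another molecule) and oligomeric esters result. The fallback closes the rings one at a time and sets out from 13. Heated alone in toluene (the dione end is thermally inert), 13 would give 3-tert-butoxy-4-[14-(2-tert-butoxy-3,6-dihydroxy-5-methoxy-4-methylphenyl)tetradecyl]cyclobut-3-ene-1,2-dione F1, which would be silylated in the same flask (TBSOTf, 2,6-lutidine) to 3-tert-butoxy-4-{14-[2-tert-butoxy-3,6-bis(tert-butyldimethylsilyloxy)-5-methoxy-4-methylphenyl]tetradecyl}cyclobut-3-ene-1,2-dione F2. Addition of 14 (1.2 equiv, −78 °C) would give 3-tert-butoxy-4-[(Z)-1-tert-butoxyprop-1-en-2-yl]-2-{14-[2-tert-butoxy-3,6-bis(tert-butyldimethylsilyloxy)-5-methoxy-4-methylphenyl]tetradecyl}-4-hydroxycyclobut-2-en-1-one F3, a second thermolysis 2,5-di-tert-butoxy-3-{14-[2-tert-butoxy-3,6-bis(tert-butyldimethylsilyloxy)-5-methoxy-4-methylphenyl]tetradecyl}-6-methylbenzene-1,4-diol F4, and Bu4NF/AcOH would remove the silyl groups to return to the route at 17, just before the Ag2O oxidation.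

2. Step 5 (mono-addition). The second dione end competes for the vinyllithium (bis-addition), and any (E)-bromide in 2 gives a lithium reagent that fragments to propyne and lithium methoxide, so that the stoichiometry drifts. The fallback moves the differentiation of the rings to the end and sets out from 11. Both ends would take 12 (2.4 equiv) to give 2,2'-(tetradecane-1,14-diyl)bis{3-tert-butoxy-4-hydroxy-4-[(Z)-1-methoxyprop-1-en-2-yl]cyclobut-2-en-1-one} F5. Thermolysis as in step 7 would give 2,2'-(tetradecane-1,14-diyl)bis(3-tert-butoxy-6-methoxy-5-methylbenzene-1,4-diol) F6, Ag2O would give 3,3'-(tetradecane-1,14-diyl)bis(2-tert-butoxy-5-methoxy-6-methylcyclohexa-2,5-diene-1,4-dione) F7, and TFA would give 3,3'-(tetradecane-1,14-diyl)bis(2-hydroxy-5-methoxy-6-methylcyclohexa-2,5-diene-1,4-dione) F8. One of the two vinylogous methyl esters of F8 would then be saponified with limiting aqueous NaOH in THF; this is statistical, but starting material, product and over-hydrolysed material differ by one acidic hydroxyl each, so they would be separated by extraction at graded pH and F8 recycled. The fallback returns to the route at 19.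

3. Step 4 (bis-dione). The di-Grignard reagent may be lost to Wurtz coupling and oligomers, or may add unevenly, so that mono-dione and over-addition products contaminate 11. The fallback builds the chain at its midpoint from two eight-carbon halves and sets out from 8. 8-Bromooct-1-ene F9 would be converted into oct-7-en-1-ylmagnesium bromide F10 and added to 8 to give bromomagnesium 2,3-di-tert-butoxy-1-(oct-7-en-1-yl)-4-oxocyclobut-2-en-1-olate F11, which TFAA would turn into 3-tert-butoxy-4-(oct-7-en-1-yl)cyclobut-3-ene-1,2-dione F12. Self-metathesis of two molecules of F12 (second-generation Grubbs catalyst RuCl2(H2IMes)(PCy3)(=CHPh), CH2Cl2, 40 °C, ethene swept out) would give (E)-4,4'-(tetradec-7-ene-1,14-diyl)bis(3-tert-butoxycyclobut-3-ene-1,2-dione) F13 (E/Z mixture, drawn as E), whose fourteen-carbon tether consists of six methylene groups on each side of the new alkene, and hydrogenation of the chain alkene alone with H2 and RhCl(PPh3)3 would return to the route at 11.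

**Further compounds**
F1 | step 7 | 3-tert-butoxy-4-[14-(2-tert-butoxy-3,6-dihydroxy-5-methoxy-4-methylphenyl)tetradecyl]cyclobut-3-ene-1,2-dione | COc1c(C)c(O)c(OC(C)(C)C)c(CCCCCCCCCCCCCCC2=C(OC(C)(C)C)C(=O)C2=O)c1O
F2 | step 7 | 3-tert-butoxy-4-{14-[2-tert-butoxy-3,6-bis(tert-butyldimethylsilyloxy)-5-methoxy-4-methylphenyl]tetradecyl}cyclobut-3-ene-1,2-dione | COc1c(C)c(O[Si](C)(C)C(C)(C)C)c(OC(C)(C)C)c(CCCCCCCCCCCCCCC2=C(OC(C)(C)C)C(=O)C2=O)c1O[Si](C)(C)C(C)(C)C
F3 | step 7 | 3-tert-butoxy-4-[(Z)-1-tert-butoxyprop-1-en-2-yl]-2-{14-[2-tert-butoxy-3,6-bis(tert-butyldimethylsilyloxy)-5-methoxy-4-methylphenyl]tetradecyl}-4-hydroxycyclobut-2-en-1-one (racemic) | COc1c(C)c(O[Si](C)(C)C(C)(C)C)c(OC(C)(C)C)c(CCCCCCCCCCCCCCC2=C(OC(C)(C)C)C(O)(/C(C)=C\OC(C)(C)C)C2=O)c1O[Si](C)(C)C(C)(C)C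
F4 | step 7 | 2,5-di-tert-butoxy-3-{14-[2-tert-butoxy-3,6-bis(tert-butyldimethylsilyloxy)-5-methoxy-4-methylphenyl]tetradecyl}-6-methylbenzene-1,4-diol | COc1c(C)c(O[Si](C)(C)C(C)(C)C)c(OC(C)(C)C)c(CCCCCCCCCCCCCCc2c(O)c(OC(C)(C)C)c(C)c(O)c2OC(C)(C)C)c1O[Si](C)(C)C(C)(C)C
F5 | step 5 | 2,2'-(tetradecane-1,14-diyl)bis{3-tert-butoxy-4-hydroxy-4-[(Z)-1-methoxyprop-1-en-2-yl]cyclobut-2-en-1-one} (diastereomer mixture) | CO\C=C(C)/C1(O)C(OC(C)(C)C)=C(CCCCCCCCCCCCCCC2=C(OC(C)(C)C)C(O)(/C(C)=C\OC)C2=O)C1=O
F6 | step 5 | 2,2'-(tetradecane-1,14-diyl)bis(3-tert-butoxy-6-methoxy-5-methylbenzene-1,4-diol) | COc1c(C)c(O)c(OC(C)(C)C)c(CCCCCCCCCCCCCCc2c(O)c(OC)c(C)c(O)c2OC(C)(C)C)c1O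
F7 | step 5 | 3,3'-(tetradecane-1,14-diyl)bis(2-tert-butoxy-5-methoxy-6-methylcyclohexa-2,5-diene-1,4-dione) | COC1=C(C)C(=O)C(OC(C)(C)C)=C(CCCCCCCCCCCCCCC2=C(OC(C)(C)C)C(=O)C(C)=C(OC)C2=O)C1=O
F8 | step 5 | 3,3'-(tetradecane-1,14-diyl)bis(2-hydroxy-5-methoxy-6-methylcyclohexa-2,5-diene-1,4-dione) | COC1=C(C)C(=O)C(O)=C(CCCCCCCCCCCCCCC2=C(O)C(=O)C(C)=C(OC)C2=O)C1=O
F9 | step 4 | 8-bromooct-1-ene | C=CCCCCCCBr
F10 | step 4 | oct-7-en-1-ylmagnesium bromide | C=CCCCCCC[Mg]Br
F11 | step 4 | bromomagnesium 2,3-di-tert-butoxy-1-(oct-7-en-1-yl)-4-oxocyclobut-2-en-1-olate (racemic) | C=CCCCCCCC1(O[Mg]Br)C(OC(C)(C)C)=C(OC(C)(C)C)C1=O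
F12 | step 4 | 3-tert-butoxy-4-(oct-7-en-1-yl)cyclobut-3-ene-1,2-dione | C=CCCCCCCC1=C(OC(C)(C)C)C(=O)C1=O
F13 | step 4 | (E)-4,4'-(tetradec-7-ene-1,14-diyl)bis(3-tert-butoxycyclobut-3-ene-1,2-dione) | CC(C)(C)OC1=C(CCCCCC/C=C/CCCCCCC2=C(OC(C)(C)C)C(=O)C2=O)C(=O)C1=O
A1 | direct plan | 3,5-dimethoxytoluene | COc1cc(C)cc(OC)c1
A2 | direct plan | 1,2,4,5-tetramethoxy-3-methylbenzene | Cc1c(OC)c(OC)cc(OC)c1OC
A3 | direct plan | 1,14-dibromotetradecane | BrCCCCCCCCCCCCCCBr
A4 | direct plan | 3-[14-(2,6-dimethoxy-4-methylphenyl)tetradecyl]-1,2,4,5-tetramethoxy-6-methylbenzene | COc1cc(C)cc(OC)c1CCCCCCCCCCCCCCc1c(OC)c(OC)c(C)c(OC)c1OC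
A5 | direct plan | 3-[14-(2,6-dihydroxy-4-methylphenyl)tetradecyl]-6-methylbenzene-1,2,4,5-tetrol | Cc1cc(O)c(CCCCCCCCCCCCCCc2c(O)c(O)c(C)c(O)c2O)c(O)c1
A6 | direct plan | 2,5-dihydroxy-3-[14-(2-hydroxy-4-methyl-3,6-dioxocyclohexa-1,4-dien-1-yl)tetradecyl]-6-methylcyclohexa-2,5-diene-1,4-dione | CC1=CC(=O)C(CCCCCCCCCCCCCCC2=C(O)C(=O)C(C)=C(O)C2=O)=C(O)C1=O
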